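The cyclohexene (C1 methyl-bearing, C2 =CH, C3 with flavonol ring B, C4 with the aroyl group, C5 with the resorcinol ring, C6 CH2) is split into two three-carbon halves. C4–C5–C6 is folded into a prochiral 1,3-diarylcyclobutanol whose carbinol carbon becomes the aroyl C=O; C1–C2–C3 arrives as a propargylic carbonate on ring B. In one flask, palladium-catalysed enantioselective C–C cleavage and allenylation forge C6–C1 and set C5; acid then turns the allene into a C1–C2–C3 allyl cation, stabilised by the 2,6-dioxygenated ring B on C3, which the enol of the unveiled C4 ketone captures to forge C3–C4. Global MOM removal ends the route.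

Key step: step 12

Remark: ring numbering as above; the target is the all-trans (3R,4R,5S) isomer; MOM = methoxymethyl; the sense of induction of the ferrocenyl ligand is not predicted here, so it is assumed that the named antipode is the one that gives (5S).

Step 1
Reactants: 1 2,4-dihydroxybenzaldehyde
Product: 2 2,4-bis(methoxymethoxy)benzaldehyde
Conditions: MOMCl, i-Pr2NEt, CH2Cl2, 0 °C → reflux
Reagents that add atoms: chloromethyl methyl ether, COCCl
Why: Williamson-type O-alkylation of both phenols by the α-chloro ether should proceed with the amine as HCl scavenger and leave the aldehyde untouched.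

Step 2
Reactants: 2 2,4-bis(methoxymethoxy)benzaldehyde; 3 but-2-ynal
Product: 6 3-(1-hydroxybut-2-yn-1-yl)-2,4-bis(methoxymethoxy)benzaldehyde (racemic), via lithium amino alkoxide 4 (not isolated), via aryllithium 5 (not isolated)
Conditions: 1-methylpiperazine, n-BuLi, THF, −20 °C; add 2; then n-BuLi, −20 °C; then 3, −78 °C → rt; aq NH4Cl
Reagents that add atoms: none
Why: In situ α-amino alkoxide protection of the aldehyde followed by directed ortho-metalation should lithiate the doubly activated position between the two MOM ethers, and the aryllithium adds 1,2 to the ynal; work-up releases the aldehyde, and the new carbinol centre is racemic and is destroyed later.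

Step 3
Reactants: 7 1-(2,4-dihydroxyphenyl)ethan-1-one
Product: 8 1-[2-hydroxy-4-(methoxymethoxy)phenyl]ethan-1-one
Conditions: MOMCl (1.05 equiv), K2CO3, acetone, rt
Reagents that add atoms: chloromethyl methyl ether, COCCl
Why: Selective Williamson alkylation is expected because the 2-OH is hydrogen-bonded to the acetyl group and stays free under weak base.

Step 4
Reactants: 6 3-(1-hydroxybut-2-yn-1-yl)-2,4-bis(methoxymethoxy)benzaldehyde; 8 1-[2-hydroxy-4-(methoxymethoxy)phenyl]ethan-1-one
Product: 10 3-hydroxy-2-[3-(1-hydroxybut-2-yn-1-yl)-2,4-bis(methoxymethoxy)phenyl]-7-(methoxymethoxy)-4H-chromen-4-one, via chalcone 9 (not isolated)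
Conditions: KOH (aq, 50%), EtOH, rt; then 30% H2O2, 0 °C → rt; AcOH to pH 6
Reagents that add atoms: hydrogen peroxide, OO
Why: Claisen–Schmidt condensation to the 2′-hydroxychalcone and Algar–Flynn–Oyamada oxidative cyclisation in the same pot should give the flavonol, since ring A has no 6′-substituent and the electron-rich alkyne and the carbinol are inert to hydroperoxide.

Step 5
Reactants: 10 3-hydroxy-2-[3-(1-hydroxybut-2-yn-1-yl)-2,4-bis(methoxymethoxy)phenyl]-7-(methoxymethoxy)-4H-chromen-4-one
Product: 11 2-[3-(1-hydroxybut-2-yn-1-yl)-2,4-bis(methoxymethoxy)phenyl]-3,7-bis(methoxymethoxy)-4H-chromen-4-one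
Conditions: MOMCl, K2CO3, acetone, rt
Reagents that add atoms: chloromethyl methyl ether, COCCl
Why: Chemoselective Williamson alkylation of the acidic enolic 3-OH is expected under weak base, the secondary propargylic alcohol not being deprotonated.

Step 6
Reactants: 11 2-[3-(1-hydroxybut-2-yn-1-yl)-2,4-bis(methoxymethoxy)phenyl]-3,7-bis(methoxymethoxy)-4H-chromen-4-one
Product: 12 1-{3-[3,7-bis(methoxymethoxy)-4-oxo-4H-chromen-2-yl]-2,6-bis(methoxymethoxy)phenyl}but-2-yn-1-yl methyl carbonate (racemic)
Conditions: ClCO2Me, pyridine, DMAP (cat.), CH2Cl2, 0 °C; filtration through basic alumina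
Reagents that add atoms: methyl chloroformate, COC(=O)Cl
Why: DMAP-catalysed acylation of the secondary alcohol installs the carbonate leaving group for the palladium step.

Step 7
Reactants: 2 2,4-bis(methoxymethoxy)benzaldehyde
Product: 13 1-ethenyl-2,4-bis(methoxymethoxy)benzene
Conditions: Ph3PCH3Br, KOt-Bu, THF, 0 °C → rt
Reagents that add atoms: methyltriphenylphosphonium bromide, C[P+](c1ccccc1)(c1ccccc1)c1ccccc1.[Br-]
Why: Wittig methylenation of the aldehyde gives the styrene.

Step 8
Reactants: 13 1-ethenyl-2,4-bis(methoxymethoxy)benzene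
Product: 14 3-[2,4-bis(methoxymethoxy)phenyl]-2,2-dichlorocyclobutan-1-one (racemic)
Conditions: Cl3CCOCl, Zn–Cu couple, Et2O/DME, rt
Reagents that add atoms: trichloroacetyl chloride, O=C(Cl)C(Cl)(Cl)Cl
Why: Thermal [2+2] cycloaddition of dichloroketene made in situ should place the carbonyl carbon on the terminal CH2 of the styrene, so the aryl group ends at C3; the racemic centre loses its chirality in the next step.

Step 9
Reactants: 14 3-[2,4-bis(methoxymethoxy)phenyl]-2,2-dichlorocyclobutan-1-one
Product: 15 3-[2,4-bis(methoxymethoxy)phenyl]cyclobutan-1-one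
Conditions: Zn dust, NH4Cl, MeOH, rt
Reagents that add atoms: none
Why: Reductive dechlorination of the α,α-dichloroketone by zinc under buffered conditions should spare the MOM ethers and gives an achiral ketone.

Step 10
Reactants: 16 4-bromobenzene-1,3-diol
Product: 17 1-bromo-2,4-bis(methoxymethoxy)benzene
Conditions: MOMCl, i-Pr2NEt, CH2Cl2, 0 °C → rt
Reagents that add atoms: chloromethyl methyl ether, COCCl
Why: Williamson-type MOM protection of both phenols.

Step 11
Reactants: 17 1-bromo-2,4-bis(methoxymethoxy)benzene; 15 3-[2,4-bis(methoxymethoxy)phenyl]cyclobutan-1-one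
Product: 19 cis-1,3-bis[2,4-bis(methoxymethoxy)phenyl]cyclobutan-1-ol (OH cis to the 3-aryl group, achiral), via aryllithium 18 (not isolated)
Conditions: n-BuLi, THF, −78 °C; then 15, −78 → 0 °C; aq NH4Cl
Reagents that add atoms: none
Why: Bromine–lithium exchange and 1,2-addition of the aryllithium from the ring face opposite the 3-aryl group should give the cis cyclobutanol, whose two ring C–C bonds at the carbinol carbon are enantiotopic.

Step 12
Reactants: 19 cis-1,3-bis[2,4-bis(methoxymethoxy)phenyl]cyclobutan-1-ol; 12 1-{3-[3,7-bis(methoxymethoxy)-4-oxo-4H-chromen-2-yl]-2,6-bis(methoxymethoxy)phenyl}but-2-yn-1-yl methyl carbonate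
Product: 21 [2,4-bis(methoxymethoxy)phenyl]{(1R,2R,6S)-2-{3-[3,7-bis(methoxymethoxy)-4-oxo-4H-chromen-2-yl]-2,6-bis(methoxymethoxy)phenyl}-6-[2,4-bis(methoxymethoxy)phenyl]-4-methylcyclohex-3-en-1-yl}methanone (octa-MOM ether of the target), via allenyl ketone 20 (not isolated)
Conditions: Pd2(dba)3·CHCl3 (2.5 mol%), (R)-N,N-dimethyl-1-[(S)-2-(diphenylphosphino)ferrocenyl]ethylamine (6 mol%), 4 Å MS, toluene, 50 °C; then CH2Cl2, CF3CO2H (0.3 equiv), 0 °C → rt; then DBU (0.5 equiv), rt; same flask
Reagents that add atoms: none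
Why: Proposed new method: zerovalent palladium ionises carbonate 12 in the SN2′ sense to an allenylpalladium methoxide (divalent palladium) that exchanges alkoxide with 19, undergoes strain-driven β-carbon elimination of one of the two enantiotopic ring bonds and reductively eliminates to allene 20 (bond C6–C1, ketone unveiled); the added acid then protonates the central allene carbon C2 to an allyl cation over C1–C2–C3 that the enol of the new ketone attacks at C3 (bond C3–C4). The closest known reactions are the palladium-catalysed asymmetric ring-opening allenylation of tert-cyclobutanols with propargylic carbonates and the acid- or gold-promoted Conia-ene-type addition of enols to allenes; new are their union in one flask and a simple aryl ketone enol as the nucleophile. Only the cyclohexene is closed, by a 6-(enolexo)-endo-trig attack on the allyl cation, since C-attack at C1 would give a cyclobutane and O-attack at C1 gives a dihydropyran that re-ionises or undergoes Claisen shift to the same product. C5 is set by the chiral P,N ligand in the C–C cleavage (catalyst control), C3 by C5 through a chair-like closure with the C5 aryl group and the ring-B-bearing cation terminus (E geometry) both equatorial, and C4 by DBU equilibration of the epimerisable ketone α-carbon to the all-equatorial trans,trans isomer. The step needs reductive elimination to outrun β-hydride loss from the primary alkylpalladium, which the chelating ligand favours, and capture of the cation at C3 over Friedel–Crafts paths, which the six-membered transition state and the blocked ortho position of the C5 aryl ring secure. Methanol from the leaving group is held by the sieves so that the acid stage should not transacetalise the MOM ethers.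

Step 13
Reactants: 21 octa-MOM ether of the target
Product: 23 (2,4-dihydroxyphenyl){(1R,2R,6S)-2-[2,6-dihydroxy-3-(3,7-dihydroxy-4-oxo-4H-chromen-2-yl)phenyl]-6-(2,4-dihydroxyphenyl)-4-methylcyclohex-3-en-1-yl}methanone (CNP0190989.1), via octakis(trimethylsilyl) ether 22 (not isolated)
Conditions: TMSOTf, 2,2′-bipyridyl, MeCN, 0 °C → rt; then H2O, rt
Reagents that add atoms: none
Why: Silyl triflate–bipyridyl activation should convert each aryl and enolic MOM ether into a TMS ether under non-protic, near-neutral conditions, and water then hydrolyses the silyl ethers; this avoids the Brønsted acid that could add the ortho-phenol of ring B to the C1=C2 alkene, and no stereocentre is touched.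

Compound list
1 | 2,4-dihydroxybenzaldehyde | O=Cc1ccc(O)cc1O | starting material
2 | 2,4-bis(methoxymethoxy)benzaldehyde | O=Cc1ccc(OCOC)cc1OCOC | intermediate
3 | but-2-ynal | CC#CC=O | starting material
4 | lithium [2,4-bis(methoxymethoxy)phenyl](4-methylpiperazin-1-yl)methanolate | [Li+].[O-]C(N1CCN(C)CC1)c1ccc(OCOC)cc1OCOC | intermediate
5 | lithium [3-lithio-2,4-bis(methoxymethoxy)phenyl](4-methylpiperazin-1-yl)methanolate | [Li+].[O-]C(N1CCN(C)CC1)c1ccc(OCOC)c([Li])c1OCOC | intermediate
6 | 3-(1-hydroxybut-2-yn-1-yl)-2,4-bis(methoxymethoxy)benzaldehyde (racemic) | CC#CC(O)c1c(OCOC)ccc(C=O)c1OCOC | intermediate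
7 | 1-(2,4-dihydroxyphenyl)ethan-1-one | CC(=O)c1ccc(O)cc1O | starting material
8 | 1-[2-hydroxy-4-(methoxymethoxy)phenyl]ethan-1-one | CC(=O)c1ccc(OCOC)cc1O | intermediate
9 | (E)-3-[3-(1-hydroxybut-2-yn-1-yl)-2,4-bis(methoxymethoxy)phenyl]-1-[2-hydroxy-4-(methoxymethoxy)phenyl]prop-2-en-1-one | CC#CC(O)c1c(OCOC)ccc(/C=C/C(=O)c2ccc(OCOC)cc2O)c1OCOC | intermediate
10 | 3-hydroxy-2-[3-(1-hydroxybut-2-yn-1-yl)-2,4-bis(methoxymethoxy)phenyl]-7-(methoxymethoxy)-4H-chromen-4-one | CC#CC(O)c1c(OCOC)ccc(-c2oc3cc(OCOC)ccc3c(=O)c2O)c1OCOC | intermediate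
11 | 2-[3-(1-hydroxybut-2-yn-1-yl)-2,4-bis(methoxymethoxy)phenyl]-3,7-bis(methoxymethoxy)-4H-chromen-4-one | CC#CC(O)c1c(OCOC)ccc(-c2oc3cc(OCOC)ccc3c(=O)c2OCOC)c1OCOC | intermediate
12 | 1-{3-[3,7-bis(methoxymethoxy)-4-oxo-4H-chromen-2-yl]-2,6-bis(methoxymethoxy)phenyl}but-2-yn-1-yl methyl carbonate (racemic) | CC#CC(OC(=O)OC)c1c(OCOC)ccc(-c2oc3cc(OCOC)ccc3c(=O)c2OCOC)c1OCOC | intermediate
13 | 1-ethenyl-2,4-bis(methoxymethoxy)benzene | C=Cc1ccc(OCOC)cc1OCOC | intermediate
14 | 3-[2,4-bis(methoxymethoxy)phenyl]-2,2-dichlorocyclobutan-1-one (racemic) | O=C1CC(c2ccc(OCOC)cc2OCOC)C1(Cl)Cl | intermediate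
15 | 3-[2,4-bis(methoxymethoxy)phenyl]cyclobutan-1-one | O=C1CC(c2ccc(OCOC)cc2OCOC)C1 | intermediate
16 | 4-bromobenzene-1,3-diol | Oc1ccc(Br)c(O)c1 | starting material
17 | 1-bromo-2,4-bis(methoxymethoxy)benzene | COCOc1ccc(Br)c(OCOC)c1 | intermediate
18 | [2,4-bis(methoxymethoxy)phenyl]lithium | [Li]c1ccc(OCOC)cc1OCOC | intermediate
19 | cis-1,3-bis[2,4-bis(methoxymethoxy)phenyl]cyclobutan-1-ol (OH cis to the 3-aryl group) | O[C@@]1(c2ccc(OCOC)cc2OCOC)C[C@@H](c2ccc(OCOC)cc2OCOC)C1 | intermediate
20 | (3S)-1,3-bis[2,4-bis(methoxymethoxy)phenyl]-7-{3-[3,7-bis(methoxymethoxy)-4-oxo-4H-chromen-2-yl]-2,6-bis(methoxymethoxy)phenyl}-5-methylhepta-5,6-dien-1-one (both allene epimers) | O=C(c1ccc(OCOC)cc1OCOC)C[C@@H](c1ccc(OCOC)cc1OCOC)CC(C)=C=Cc1c(OCOC)ccc(-c2oc3cc(OCOC)ccc3c(=O)c2OCOC)c1OCOC | intermediate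
21 | [2,4-bis(methoxymethoxy)phenyl]{(1R,2R,6S)-2-{3-[3,7-bis(methoxymethoxy)-4-oxo-4H-chromen-2-yl]-2,6-bis(methoxymethoxy)phenyl}-6-[2,4-bis(methoxymethoxy)phenyl]-4-methylcyclohex-3-en-1-yl}methanone | CC1=C[C@@H](c2c(OCOC)ccc(-c3oc4cc(OCOC)ccc4c(=O)c3OCOC)c2OCOC)[C@H](C(=O)c2ccc(OCOC)cc2OCOC)[C@@H](c2ccc(OCOC)cc2OCOC)C1 | intermediate
22 | octakis(trimethylsilyl) ether of the target, (1R,2R,6S) | CC1=C[C@@H](c2c(O[Si](C)(C)C)ccc(-c3oc4cc(O[Si](C)(C)C)ccc4c(=O)c3O[Si](C)(C)C)c2O[Si](C)(C)C)[C@H](C(=O)c2ccc(O[Si](C)(C)C)cc2O[Si](C)(C)C)[C@@H](c2ccc(O[Si](C)(C)C)cc2O[Si](C)(C)C)C1 | intermediate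
23 | (2,4-dihydroxyphenyl){(1R,2R,6S)-2-[2,6-dihydroxy-3-(3,7-dihydroxy-4-oxo-4H-chromen-2-yl)phenyl]-6-(2,4-dihydroxyphenyl)-4-methylcyclohex-3-en-1-yl}methanone | CC1=C[C@@H](c2c(O)ccc(-c3oc4cc(O)ccc4c(=O)c3O)c2O)[C@H](C(=O)c2ccc(O)cc2O)[C@@H](c2ccc(O)cc2O)C1 | target

Total step count: 13 steps.
Longest linear sequence: 7 steps (steps 1, 2, 4, 5, 6, 12, 13; the cyclobutanol branch 1, 7, 8, 9, 11, 12, 13 is equally long).

Steps most likely to fail

1. Step 12 (Proposed new method). What may go wrong: β-hydride loss or protodemetalation of the primary alkylpalladium before reductive elimination, weak discrimination of the enantiotopic ring bonds, and, in the acid stage, oligomerisation of the allyl cation or partial loss of MOM groups. The fallback uses known chemistry and separates the two bond formations. It sets out from 19 and 12: the palladium-catalysed ring-opening allenylation is run alone and allenyl ketone 20 is isolated. TBSOTf and Et3N in CH2Cl2 convert it into the tert-butyldimethylsilyl enol ether F1. C3–C4 is then closed by the gold-catalysed carbocyclisation of silyl enol ethers onto allenes ((Ph3P)AuCl and AgSbF6, a monovalent gold catalyst, CH2Cl2/MeOH, rt), followed by DBU equilibration. The fallback comes back to the route at 21.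

2. Step 13. What may go wrong: incomplete cleavage of the eight acetals, silyl-triflate-induced addition of the ring-B phenol to the C1=C2 alkene or ketalisation with the C4 ketone, and air oxidation of the free polyphenol during isolation. The fallback sets out from 21: the MOM ethers are cleaved by soft-nucleophile transacetalisation (ZnBr2, n-PrSH, CH2Cl2, 0 °C). The crude polyphenol is acetylated at once (Ac2O, pyridine) to the octaacetate F2, which can be purified on silica. Mild methanolysis (K2CO3, MeOH, 0 °C, argon) then releases the phenols, and the fallback comes back at 23.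

3. Step 2. What may go wrong: lithiation ortho to the amino alkoxide instead of between the MOM ethers, incomplete masking of the aldehyde, and consumption or polymerisation of the sensitive ynal by residual butyllithium. The fallback sets out from 2: the aldehyde is protected as the dimethyl acetal F3 (HC(OMe)3, PPTS cat., MeOH). Lithiation between the two MOM ethers (n-BuLi, THF, 0 °C) and a DMF quench give the aldehyde F4. 1-Propynylmagnesium bromide (THF, 0 °C) gives the carbinol F5. Mild acetal hydrolysis (PPTS, acetone/H2O, rt) brings the fallback back to the route at 6.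

Further compounds
F1 | step 12 | (Z)-tert-butyldimethylsilyl enol ether of allenyl ketone 20, (3S) | CC(C)(C)[Si](C)(C)O/C(c1ccc(OCOC)cc1OCOC)=C\[C@@H](c1ccc(OCOC)cc1OCOC)CC(C)=C=Cc1c(OCOC)ccc(-c2oc3cc(OCOC)ccc3c(=O)c2OCOC)c1OCOC
F2 | step 13 | octaacetate of the target, (1R,2R,6S) | CC1=C[C@@H](c2c(OC(C)=O)ccc(-c3oc4cc(OC(C)=O)ccc4c(=O)c3OC(C)=O)c2OC(C)=O)[C@H](C(=O)c2ccc(OC(C)=O)cc2OC(C)=O)[C@@H](c2ccc(OC(C)=O)cc2OC(C)=O)C1
F3 | step 2 | 1-(dimethoxymethyl)-2,4-bis(methoxymethoxy)benzene | COC(OC)c1ccc(OCOC)cc1OCOC
F4 | step 2 | 3-(dimethoxymethyl)-2,6-bis(methoxymethoxy)benzaldehyde | COC(OC)c1ccc(OCOC)c(C=O)c1OCOC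
F5 | step 2 | 1-[3-(dimethoxymethyl)-2,6-bis(methoxymethoxy)phenyl]but-2-yn-1-ol (racemic) | CC#CC(O)c1c(OCOC)ccc(C(OC)OC)c1OCOC
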